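All runs stem from a simulated flask for substances that don't exist; the scatter is artificial.

The charge changed from flask to flask but the loading did not: free catalyst stayed at 6.1 mol% of the substrate. One turnover therefore meant the same fraction of the charge in each flask, and I compared flasks by the fraction converted to target at 2.5 min. The zero of my scale was a cycle indifferent to the charge, with equal turnovers per catalyst and so an equal fraction everywhere.

| flask | substrate | free catalyst | added ligand | remark | time |
|---|---|---|---|---|---|
| zeta | 0.0049 M | 6.1 mol% | 22 mM | run made earlier |  |
| delta | 0.12 M | 6.1 mol% | 22 mM | run made earlier |  |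
| east | 0.0040 M | 6.1 mol% | 22 mM |  | 2.5 min |
| north-east | 0.012 M | 6.1 mol% | 22 mM |  | 2.5 min |
| north | 0.030 M | 6.1 mol% | 22 mM |  | 2.5 min |
| west | 0.10 M | 6.1 mol% | 22 mM |  | 2.5 min |

| zeta: time / min | zeta: target / % | delta: time / min | delta: target / % |
|---|---|---|---|
| 0.200 | 0 | 0.333 | 3.1 |
| 0.500 | 0.2 | 0.833 | 9.0 |
| 1.00 | 1.0 | 1.50 | 16.6 |
| 2.50 | 3.6 | 2.50 | 22.0 |

(readings scatter by 1 percentage point)

* [target] at the end for east, north-east, north, west, in this order
* the course of these numbers from the first flask to the last (rises all the way / falls all the way / hardly changes / rises, then falls / falls, then rises)

- in percentages every species weighs as the substrate in it: one self-condensation product or resting dimer counts as two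
- steps under discussion: 2 substrate -> self-condensation product; free catalyst + added ligand <-> idle complex; catalyst intermediate B -> free catalyst + target; catalyst intermediate A <-> catalyst intermediate B; substrate + free catalyst -> catalyst intermediate A; 2 catalyst intermediate A <-> resting dimer
- "hardly changes" means that all values lie within two and a half points (for a concentration: within two and a half percent of the largest)

The fraction was not equal: it stood at 3.6% in zeta and 22.0% in delta at that time. These two readings gave 0.566 for the charge slope, the rise in the logarithm of the fraction per rise in the logarithm of the charge. I took slope zero as a saturated cycle and slope one as capture of substrate being the rate-limiting step.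

That gave me a bracket for north. From above, slope one from zeta reached 22.0%, and a fraction rising with charge stopped at delta's reading. From below, the flat case gave zeta's reading. I tightened this by assuming that the slope falls as the charge grows, which puts the straight line between the two runs under the curve, at 10.0%. For west the same line gave 19.8%. The scatter of 1 percentage point on zeta's small reading left this low edge soft. I committed to the line, which gave 1.28 × 10⁻⁴ M, 7.17 × 10⁻⁴ M, 0.00301 M and 0.0198 M.

The forecast gave 1.000 × 10⁻⁴ M, 9.000 × 10⁻⁴ M, 0.0045 M and 0.022 M, a course that rises all the way, reasoning that “capture of substrate is limiting at low concentration”. Its north, 15.0% of the charge, lay inside my bracket and above my line.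

The flasks gave 7.84 × 10⁻⁵ M, 6.36 × 10⁻⁴ M, 0.00326 M and 0.0208 M, a course that rises all the way. North, at 10.9%, stood inside its bracket, and west stood at 20.8% against the 19.8% of my line. The charge slope read 0.905 from east to north-east and 0.539 from north to west, on either side of 0.566.

    2 substrate → self-condensation product (k = 0.0386 /M/s)
    free catalyst + added ligand ⇌ idle complex (K = 29.8 /M, k = 0.547 /M/s)
    catalyst intermediate B → free catalyst + target (k = 0.253 /s)
    catalyst intermediate A ⇌ catalyst intermediate B (K = 0.440, k = 5.59 /s)
    substrate + free catalyst → catalyst intermediate A (k = 0.891 /M/s)
    2 catalyst intermediate A ⇌ resting dimer, settled at all times (K = 89.5 /M)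

Target in west stood at 0.0208 M for two reasons acting together: the reading was taken at 2.50 min and not ten times later, and catalyst intermediate B ran back to catalyst intermediate A. Read at 25.0 min, the west run gave 0.0468 M. With that back reaction taken away, the west run gave 0.0282 M at 2.50 min.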